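I keep the books on the nucleophile and not on the clock: cedar's electrophile reads 74.2% at 1.50 min and 71.3% at 20.0 min, a drift of a few scatters, and larch's stays near 49.6% throughout.

the same everywhere: electrophile 0.58 M
- cedar: nucleophile 0.31 M; run made earlier
- larch: nucleophile 0.57 M; run made earlier
- dusk: nucleophile 0.610 M; time 30 min
- noon: nucleophile 0.910 M; time 30 min

- cedar (time / min: electrophile / %, target / %): 1.50: 74.2, 26.9; 4.00: 72.6, 26.6; 10.0: 71.4, 29.1; 20.0: 71.3, 29.2
- larch (time / min: electrophile / %, target / %): 5.00: 49.6, 48.9; 10.0: 50.4, 50.4; 15.0: 51.0, 49.7; 20.0: 49.9, 49.2

(standard deviation of a reading: 1 percentage point)

1. part of the electrophile that has reacted at the end, dusk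
2. part of the electrophile that has reacted at the end, noon
3. what raising the concentration of nucleophile from its lowest to its highest value here does to the part of the electrophile that has reacted (changes below 5 percentage points count as none) (it falls / no change / it rises)

- what was read earlier has a scatter of 1 percentage point, one standard deviation

Larch, the run nearest to dusk, has lost on average 49.8% of its electrophile, which is 0.289 M for 0.57 M of nucleophile. That gives a price of 1.97, the moles of nucleophile charged per mole of electrophile reacted. Cedar's last two readings give 1.87, so the price holds roughly across both charges, and I take the nucleophile as the limiting reagent.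

Now my ledger. Dusk enters c(nucleophile) = 0.610 M. At this price it buys 0.310 M of electrophile, one mole of nucleophile per mole going with the target, I suppose, and the other 0.300 M going somewhere the readings do not show. The books close at 53.4% reacted. Noon enters 0.910 M, which buys 0.462 M, less than the 0.58 M of electrophile charged, so it closes at 79.6%. That entry stretches the price well beyond the charges tried.

The forecast gives 53% (50% to 56%) for dusk and 79% (68% to 83%) for noon, says it rises, and rests on this: “the nucleophile runs out at two equivalents per electrophile”.

The flask gives 52.3% for dusk and 74.3% for noon, so it rises, by 22 percentage points.

    2 nucleophile → homo dimer (k = 0.00293 /M/s)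
    nucleophile + acid set free ⇌ protonated nucleophile, settled at all times (K = 2120 /M)
    electrophile + nucleophile ⇌ acid set free + target (K = 4.87, k = 0.0515 /M/s)

In dusk at the asked time, the step joining electrophile and nucleophile, taken by itself and both ways together, relaxes with a half-life of 0.642 min, far shorter than the 30 min asked. At 300 min the answer for dusk stands at 52.1%. Read back from the results, the price is 2.01 for dusk and 2.11 for noon, against the 1.97 I read from the larch readings. For the neighbour of dusk with 0.14 M of electrophile, the same 0.610 M of nucleophile buys 0.310 M, more than that charge, so I expect the electrophile to go first. The computed flask shows 99.8% reacted, with 0.22% of the electrophile left.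

(The numbers in the tables stem from a simulated flask on assumed constants; the scatter is artificial.)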